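**Plan**
Cuts (labdane numbering): both acetates; C11–C12 (sulfone alkylation by the C5 allylic chloride); C9–C11 (methylenation, then hydroboration of a C9 ketone); C3–C4 of ring A; C10–C1 and C10–CH3 (two enolate alkylations).
Feature used: ring B (C5–C10 with the C8 methyl and C7=C8) plus C4 and its two methyls is (S)-carvone with its isopropenyl group. With an acetonyl arm C1–C3 on C10, ring A lacks only the C3–C4 bond, made from a tertiary cation at C4 and the enol carbon C3.
Forward: ring B is bought; C10 is made quaternary (steps 1–2); the arm becomes a methyl ketone (step 3); ring A closes by cationic alkylation of its silyl enol ether (steps 4–6); C11 and then C12–C16 are added (steps 8–13).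
Stereochemistry: C5 from (S)-carvone; C10 by alkylation anti to isopropenyl (gives the trans fusion); C2 by equatorial hydride attack; C9 by hydroboration anti to the C10 methyl; 13E from the purchased chloride.
Key step: step 6

Remark: the purchased C5 allylic chloride is assumed to be the pure E isomer; drimane/labdane numbering is used for all bicyclic compounds.

Step 1
Reactants: 1 (S)-carvone; 2 iodomethane
Product: 3 (5S)-6-methylcarvone (both C6 epimers)
Conditions: LDA, THF, −78 °C; MeI, −78 → 0 °C
Reagents that add atoms: iodomethane (2), CI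
Why: Kinetic deprotonation of the enone at its only sp3 α-carbon (C6) and C-methylation of the lithium enolate (enolate alkylation) is standard for carvone, and the C6 configuration is irrelevant because this carbon is enolised again in step 2.

Step 2
Reactants: 3 (5S)-6-methylcarvone; 4 allyl bromide
Product: 5 (5R,6R)-6-allyl-6-methylcarvone (allyl trans to isopropenyl)
Conditions: LDA, THF, −78 → −20 °C; DMPU, allyl bromide, −78 °C → rt
Reagents that add atoms: allyl bromide (4), C=CCBr
Why: Alkylation of the tetrasubstituted lithium enolate (enolate alkylation) should occur on the face anti to the neighbouring isopropenyl group, creating the quaternary carbon (C10 of the target) with the allyl arm trans and the methyl cis to isopropenyl, which later gives the trans ring fusion.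

Step 3
Reactants: 5 (5R,6R)-6-allyl-6-methylcarvone
Product: 6 (5R,6R)-6-acetonyl-6-methylcarvone [2,6-dimethyl-6-(2-oxopropyl)-5-(prop-1-en-2-yl)cyclohex-2-en-1-one]
Conditions: PdCl2 (10 mol %), CuCl (co-catalyst), O2 (1 atm), DMF–H2O, rt
Reagents that add atoms: water, O
Why: The Tsuji–Wacker oxidation should convert only the monosubstituted terminal alkene into the methyl ketone (Markovnikov), because the 1,1-disubstituted isopropenyl group and the conjugated trisubstituted alkene are inert under these conditions.

Step 4
Reactants: 6 (5R,6R)-6-acetonyl-6-methylcarvone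
Product: 7 (5S,6R)-5-(2-chloropropan-2-yl)-2,6-dimethyl-6-(2-oxopropyl)cyclohex-2-en-1-one (spatial arrangement as in 6)
Conditions: HCl (4 M in dioxane), CH2Cl2, −20 → 0 °C; used crude
Reagents that add atoms: hydrogen chloride, Cl
Why: Markovnikov hydrochlorination of the electron-rich 1,1-disubstituted alkene stores the C4 cation as a tertiary chloride under conditions too mild to drive aldol or Prins reactions of the ketones or to touch the electron-poor enone double bond.

Step 5
Reactants: 7 tertiary chloride
Product: 8 (5S,6R)-5-(2-chloropropan-2-yl)-2,6-dimethyl-6-[2-(trimethylsilyloxy)prop-2-en-1-yl]cyclohex-2-en-1-one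
Conditions: LDA, Me3SiCl (in situ quench), THF, −78 °C; non-aqueous work-up, used crude
Reagents that add atoms: chlorotrimethylsilane, C[Si](C)(C)Cl
Why: Kinetic enolisation with LDA should take a methyl proton in preference to the neopentyl-type C1–H or the γ-H of the enone, and O-silylation (kinetic silyl enol ether formation) then fixes C3 as the only nucleophilic carbon and removes the electrophilic C2 carbonyl, while the tertiary chloride is not attacked by the hindered amide at −78 °C.

Step 6
Reactants: 8 silyl enol ether chloride
Product: 9 (5R,10R)-11-nordrim-7-ene-2,9-dione (trans-fused; C2 ketone and C9 enone)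
Conditions: TiCl4, CH2Cl2, −78 °C; aq. NaHCO3
Reagents that add atoms: none
Why: TiCl4 ionises the tertiary C4–Cl bond, C3 of the silyl enol ether attacks the C4 cation, and the silyl group leaves the resulting oxocarbenium ion as Me3SiCl, so the C3–C4 bond and the C2 ketone appear together. The closest known reaction type is the Lewis acid-mediated α-tert-alkylation of silyl enol ethers with tertiary alkyl chlorides (SN1 alkylation of an enol derivative), run here intramolecularly. Ring A closes in the 6-(enolendo)-exo-tet mode through a chair-like transition state in which the C10–C1 and C5–C4 bonds are both equatorial on ring B. No stereocentre is created (C4 becomes the gem-dimethyl carbon), and the trans fusion is inherited from the anti arrangement of the C10 arm and the C5 substituent set in step 2. The step needs C–C bond formation at C3 to outrun proton loss or hydride shift from C5, Prins-type attack of an alkene on a free methyl ketone, O-alkylation and aldol addition to C9; the preformed chloride ionised without protic acid at −78 °C, the masking of the C2 carbonyl as a regiodefined nucleophile, and the hindered conjugated C9 carbonyl (reachable only by a strained five-membered enolendo closure) should secure this.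

Step 7
Reactants: 9 enedione
Product: 10 (2S,5R,10R)-2-hydroxy-11-nordrim-7-en-9-one (axial OH syn to the C10 methyl)
Conditions: NaBH4, MeOH–CH2Cl2, −78 → −40 °C
Reagents that add atoms: none
Why: Borohydride should reduce the saturated C2 ketone in preference to the conjugated C9 carbonyl flanked by quaternary C10 (chemoselective carbonyl reduction), and hydride must arrive equatorially because the axial trajectory is blocked by the syn-axial methyls on C4 and C10, which gives the axial 2S alcohol.

Step 8
Reactants: 10 hydroxy enone
Product: 11 (2S,5R,10R)-drima-7,9(11)-dien-2-ol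
Conditions: Ph3PCH3Br, KOtBu (excess), toluene, 90 °C
Reagents that add atoms: methyltriphenylphosphonium bromide, [Br-].C[P+](c1ccccc1)(c1ccccc1)c1ccccc1
Why: Wittig methylenation with excess ylide in hot toluene is the standard answer to hindered ketones and adds 1,2 to the enone to give the exocyclic 1,3-diene, the free hydroxyl being only reversibly deprotonated.

Step 9
Reactants: 11 hydroxy diene
Product: 13 (2S,5R,9R,10R)-drim-7-ene-2,11-diol, via B-alkyl-9-BBN adduct 12 (not isolated)
Conditions: 9-BBN (excess), THF, rt → 60 °C; then NaOH, 30% H2O2, 0 °C → rt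
Reagents that add atoms: hydrogen peroxide, OO
Why: Anti-Markovnikov hydroboration with the bulky borane should occur only at the exocyclic methylene (the trisubstituted C7=C8 bond is inert) and deliver H to C9 from the face opposite the axial C10 methyl, so that C11 ends up cis to that methyl (9R), and oxidation proceeds with retention.

Step 10
Reactants: 13 diol
Product: 14 (2S,5R,9R,10R)-11-(phenylsulfanyl)drim-7-en-2-ol
Conditions: PhSSPh, n-Bu3P, pyridine, rt → 45 °C
Reagents that add atoms: diphenyl disulfide, c1ccc(SSc2ccccc2)cc1
Why: The Hata reaction turns the primary alcohol into its phenyl sulfide by SN2 displacement of the alkoxyphosphonium ion, whereas the axial secondary C2 hydroxyl, shielded by two syn-axial methyls, cannot be displaced.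

Step 11
Reactants: 14 hydroxy sulfide
Product: 15 (2S,5R,9R,10R)-11-(phenylsulfonyl)drim-7-en-2-ol
Conditions: (NH4)6Mo7O24·4H2O (cat.), 30% H2O2, EtOH, 0 °C → rt
Reagents that add atoms: hydrogen peroxide, OO
Why: Molybdate-catalysed peroxide oxidation of sulfide to sulfone is chemoselective and should leave the trisubstituted alkene and the secondary alcohol untouched.

Step 12
Reactants: 15 hydroxy sulfone; 16 (E)-4-chloro-3-methylbut-2-en-1-yl acetate
Product: 17 (2S,5R,9R,10R,13E)-2-hydroxy-11-(phenylsulfonyl)labda-7,13-dien-15-yl acetate (both C11 epimers)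
Conditions: n-BuLi (2.1 equiv), THF–DMPU, −78 °C; then 16, −78 → −30 °C
Reagents that add atoms: (E)-4-chloro-3-methylbut-2-en-1-yl acetate (16), CC(=O)OC/C=C(\C)CCl
Why: The alkoxide/α-sulfonyl carbanion dianion should displace the primary allylic chloride by SN2 at carbon (Julia-type sulfone alkylation), forming C11–C12 without touching the E-configured C13=C14 bond, and the temporary stereocentre at C11 is removed in step 13.

Step 13
Reactants: 17 sulfonyl acetate
Product: 19 (2S,5R,9R,10R,13E)-labda-7,13-diene-2,15-diol, via sulfonyl diol 18 (not isolated)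
Conditions: K2CO3, MeOH, rt; then Na2HPO4, 6% Na(Hg), MeOH–THF, −20 °C → rt
Reagents that add atoms: none
Why: Methanolysis first removes the allylic acetate so that no allylic ester meets the reductant, and buffered sodium amalgam then cleaves the C–S bond by electron transfer (reductive desulfonylation) without affecting the alkenes or C9.

Step 14
Reactants: 19 diol
Product: 20 (2S,5R,9R,10R,13E)-labda-7,13-diene-2,15-diyl diacetate (target)
Conditions: Ac2O, pyridine, DMAP (cat.), CH2Cl2, rt
Reagents that add atoms: acetic anhydride, CC(=O)OC(C)=O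
Why: DMAP-catalysed acylation should esterify both the primary allylic and the hindered axial secondary hydroxyl without touching any stereocentre.

**Compound list**
1 | (S)-carvone | CC1=CC[C@@H](CC1=O)C(C)=C | starting material
2 | iodomethane | CI | starting material
3 | (5S)-6-methylcarvone, C6 epimers | CC1=CC[C@@H](C(C)C1=O)C(C)=C | intermediate
4 | allyl bromide | C=CCBr | starting material
5 | (5R,6R)-6-allyl-6-methylcarvone | C=CC[C@]1(C)[C@@H](C(C)=C)CC=C(C)C1=O | intermediate
6 | (5R,6R)-6-acetonyl-6-methylcarvone | CC(=O)C[C@]1(C)[C@@H](C(C)=C)CC=C(C)C1=O | intermediate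
7 | (5S,6R)-5-(2-chloropropan-2-yl)-2,6-dimethyl-6-(2-oxopropyl)cyclohex-2-en-1-one | CC(=O)C[C@]1(C)[C@@H](C(C)(C)Cl)CC=C(C)C1=O | intermediate
8 | (5S,6R)-5-(2-chloropropan-2-yl)-2,6-dimethyl-6-[2-(trimethylsilyloxy)prop-2-en-1-yl]cyclohex-2-en-1-one | C=C(O[Si](C)(C)C)C[C@]1(C)[C@@H](C(C)(C)Cl)CC=C(C)C1=O | intermediate
9 | (5R,10R)-11-nordrim-7-ene-2,9-dione, trans-fused | O=C1C(C)=CC[C@@H]2C(C)(C)CC(=O)C[C@@]12C | intermediate
10 | (2S,5R,10R)-2-hydroxy-11-nordrim-7-en-9-one | O=C1C(C)=CC[C@@H]2C(C)(C)C[C@H](O)C[C@@]12C | intermediate
11 | (2S,5R,10R)-drima-7,9(11)-dien-2-ol | C=C1C(C)=CC[C@@H]2C(C)(C)C[C@H](O)C[C@@]12C | intermediate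
12 | B-(2-hydroxydrim-7-en-11-yl)-9-borabicyclo[3.3.1]nonane, configuration as in 13 | C1CC2CCCC(C1)B2C[C@@H]1C(C)=CC[C@@H]2C(C)(C)C[C@H](O)C[C@@]12C | intermediate (not isolated)
13 | (2S,5R,9R,10R)-drim-7-ene-2,11-diol | OC[C@@H]1C(C)=CC[C@@H]2C(C)(C)C[C@H](O)C[C@@]12C | intermediate
14 | (2S,5R,9R,10R)-11-(phenylsulfanyl)drim-7-en-2-ol | c1ccccc1SC[C@@H]1C(C)=CC[C@@H]2C(C)(C)C[C@H](O)C[C@@]12C | intermediate
15 | (2S,5R,9R,10R)-11-(phenylsulfonyl)drim-7-en-2-ol | O=S(=O)(c1ccccc1)C[C@@H]1C(C)=CC[C@@H]2C(C)(C)C[C@H](O)C[C@@]12C | intermediate
16 | (E)-4-chloro-3-methylbut-2-en-1-yl acetate | CC(=O)OC/C=C(\C)CCl | starting material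
17 | (2S,5R,9R,10R,13E)-2-hydroxy-11-(phenylsulfonyl)labda-7,13-dien-15-yl acetate, C11 epimers | CC(=O)OC/C=C(\C)CC([C@@H]1C(C)=CC[C@@H]2C(C)(C)C[C@H](O)C[C@@]12C)S(=O)(=O)c1ccccc1 | intermediate
18 | (2S,5R,9R,10R,13E)-11-(phenylsulfonyl)labda-7,13-diene-2,15-diol, C11 epimers | OC/C=C(\C)CC([C@@H]1C(C)=CC[C@@H]2C(C)(C)C[C@H](O)C[C@@]12C)S(=O)(=O)c1ccccc1 | intermediate (not isolated)
19 | (2S,5R,9R,10R,13E)-labda-7,13-diene-2,15-diol | OC/C=C(\C)CC[C@@H]1C(C)=CC[C@@H]2C(C)(C)C[C@H](O)C[C@@]12C | intermediate
20 | (2S,5R,9R,10R,13E)-labda-7,13-diene-2,15-diyl diacetate | CC(=O)OC/C=C(\C)CC[C@@H]1C(C)=CC[C@@H]2C(C)(C)C[C@H](OC(C)=O)C[C@@]12C | target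

**Step count**
Total steps: 14. Longest linear sequence: 14 steps (1 to 20); 2, 4 and 16 are purchased.

**Steps most likely to fail**

Step 6 (ring closure). After ionisation the tertiary cation may lose a proton or take a hydride from C5 faster than it is captured, which would also endanger the C5 configuration. The silyl enol ether may also be cleaved by traces of HCl before it is alkylated. The fallback generates the cation by protonation and traps it with a chloro-olefin (cation–vinyl chloride annulation). It sets out from 3: LDA, then 2,3-dichloropropene and NaI in THF–DMPU, should give (5R,6R)-6-(2-chloroallyl)-6-methylcarvone F1 with the same anti alkylation as in step 2. In 98% formic acid (rt → 50 °C, aqueous work-up) the isopropenyl group is protonated. The terminal carbon of the 2-chloroallyl group, a masked methyl-ketone enol with no electrophilic carbonyl, captures the C4 cation, and hydrolysis of the α-chloro cation gives enedione 9, where the route is rejoined.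

Step 12 (sulfone alkylation). The hindered carbanion may be acylated or protonated by the acetate of the electrophile instead of displacing chloride. The fallback carries the C5 unit as a silyl ether. From 16, acid-catalysed methanolysis (AcCl cat., MeOH, 0 °C) should give (E)-4-chloro-3-methylbut-2-en-1-ol F2, and TBSCl/imidazole its tert-butyldimethylsilyl ether F3. The dianion of 15 is alkylated with F3 to the silyloxy sulfone F4, buffered Na(Hg) gives the desulfonylated silyl ether F5, and TBAF in THF releases diol 19, where the route is rejoined.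

Step 8 (methylenation). The ylide may act as a base (γ-deprotonation towards C6) or fail to add to the C9 carbonyl next to quaternary C10. The fallback is a Peterson olefination in two operations. From 10, Me3SiCH2Li/CeCl3 (excess, THF, −78 °C), a small and weakly basic organocerium nucleophile, should add to C9 to give the β-hydroxysilane F6. KH in THF then eliminates the silanolate regiospecifically to diene 11, where the route is rejoined.

**Further compounds**
F1 | step 6 | (5R,6R)-6-(2-chloroprop-2-en-1-yl)-2,6-dimethyl-5-(prop-1-en-2-yl)cyclohex-2-en-1-one | C=C(Cl)C[C@]1(C)[C@@H](C(C)=C)CC=C(C)C1=O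
F2 | step 12 | (E)-4-chloro-3-methylbut-2-en-1-ol | OC/C=C(\C)CCl
F3 | step 12 | tert-butyl{[(E)-4-chloro-3-methylbut-2-en-1-yl]oxy}dimethylsilane | CC(C)(C)[Si](C)(C)OC/C=C(\C)CCl
F4 | step 12 | (2S,5R,9R,10R,13E)-15-(tert-butyldimethylsilyloxy)-11-(phenylsulfonyl)labda-7,13-dien-2-ol, C11 epimers | CC(C)(C)[Si](C)(C)OC/C=C(\C)CC([C@@H]1C(C)=CC[C@@H]2C(C)(C)C[C@H](O)C[C@@]12C)S(=O)(=O)c1ccccc1
F5 | step 12 | (2S,5R,9R,10R,13E)-15-(tert-butyldimethylsilyloxy)labda-7,13-dien-2-ol | CC(C)(C)[Si](C)(C)OC/C=C(\C)CC[C@@H]1C(C)=CC[C@@H]2C(C)(C)C[C@H](O)C[C@@]12C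
F6 | step 8 | (2S,5R,10R)-11-(trimethylsilyl)drim-7-ene-2,9-diol, C9 configuration undefined | C[Si](C)(C)CC1(O)C(C)=CC[C@@H]2C(C)(C)C[C@H](O)C[C@@]12C
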